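The cyclohexene ring is disconnected at C1–C6, the bond that lies allylic to C4=C5 and next to C7, so that C7–C1–C6–C5=C4 reads as a γ,δ-unsaturated acid. One Ireland–Claisen ring contraction of a D-galacturonic acid 6,2-lactone makes this bond, closes the carbocycle, moves the alkene to C4=C5 and sets the C1 oxygen and the C6 chlorine trans, ready for oxirane closure. The precursor is the δ-lactone in which C2–C5 of the sugar carry a 3,4-acetonide and a 5-O-triethylsilyl ether, and C1 has become an (E)-2-chlorovinyl group; C7, C1, C2, C3 and C4 of the target are C6–C2 of the sugar.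

Key step: step 9

Numbering: target atoms are C1 (oxirane carbon bearing C7), C2 (benzoate), C3 (carbinol), C4=C5 and C6 (oxirane CH); sugar atoms keep the numbers of D-galacturonic acid.
Remark on the design: O5 of the precursor is a triethylsilyl ether so that one acid treatment after the rearrangement removes it together with the acetonide, before the acid-sensitive vinyl oxirane exists.

Step 1
Reactants: 1 D-galactose
Product: 2 benzyl α-D-galactopyranoside
Conditions: BnOH (solvent), anhydrous HCl (cat.), 60 °C; Et2O trituration, recrystallisation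
Reagents that add atoms: benzyl alcohol, OCc1ccccc1
Why: Fischer glycosidation under thermodynamic control should favour the α-pyranoside (anomeric effect), which crystallises; the anomeric configuration is immaterial because C1 is unmasked in step 4.

Step 2
Reactants: 2 benzyl α-D-galactopyranoside
Product: 3 benzyl 3,4-O-isopropylidene-α-D-galactopyranoside
Conditions: 2,2-dimethoxypropane (1.5 equiv), p-TsOH·H2O (cat.), acetone, rt; Et3N; MeOH–H2O (10:1), 50 °C
Reagents that add atoms: 2,2-dimethoxypropane, COC(C)(C)OC
Why: Acid-catalysed transacetalisation (acetonide formation) should select the only cis-vicinal diol, O3/O4, as a cis-fused dioxolane and leave O2 and O6 free, any labile mixed acetal at O6 being cleaved in the aqueous methanol work-up.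

Step 3
Reactants: 3 benzyl 3,4-O-isopropylidene-α-D-galactopyranoside
Product: 4 benzyl 3,4-O-isopropylidene-α-D-galactopyranosiduronic acid
Conditions: TEMPO (0.2 equiv), PhI(OAc)2 (2.5 equiv), CH2Cl2–H2O (2:1), rt
Reagents that add atoms: water, O
Why: The oxoammonium (TEMPO/PhI(OAc)2) oxidation takes the primary C6 alcohol through the aldehyde hydrate to the acid and should leave the secondary C2 hydroxyl untouched.

Step 4
Reactants: 4 benzyl 3,4-O-isopropylidene-α-D-galactopyranosiduronic acid
Product: 5 3,4-O-isopropylidene-D-galactopyranuronic acid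
Conditions: H2 (1 atm), 10% Pd/C, EtOAc–MeOH, rt; used directly
Reagents that add atoms: none
Why: Catalytic hydrogenolysis of the benzyl glycoside frees the lactol under neutral conditions that the acetonide tolerates.

Step 5
Reactants: 5 3,4-O-isopropylidene-D-galactopyranuronic acid
Product: 6 6,7-dideoxy-3,4-O-isopropylidene-L-galacto-hept-6-ynonic acid
Conditions: dimethyl (1-diazo-2-oxopropyl)phosphonate (1.5 equiv), K2CO3 (4 equiv), MeOH, 0 °C to rt; citric acid to pH 4, EtOAc
Reagents that add atoms: dimethyl (1-diazo-2-oxopropyl)phosphonate, CC(=O)C(=[N+]=[N-])P(=O)(OC)OC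
Why: Seyferth–Gilbert homologation in its Ohira–Bestmann form converts the open-chain aldehyde of the lactol into the terminal alkyne without touching a stereocentre; the uronate reacts as its carboxylate, which keeps H5 non-acidic and so blocks β-elimination of O4.

Step 6
Reactants: 6 6,7-dideoxy-3,4-O-isopropylidene-L-galacto-hept-6-ynonic acid
Product: 7 6,7-dideoxy-3,4-O-isopropylidene-L-galacto-hept-6-ynono-1,5-lactone
Conditions: EDC·HCl (1.5 equiv), DMAP (0.1 equiv), CH2Cl2 (0.01 M), 0 °C to rt
Reagents that add atoms: none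
Why: Carbodiimide lactonisation can only engage O2 of the sugar (O3 and O4 are blocked and O5 would give an α-lactone), so the cis-fused δ-lactone should form with retention at C2 and without the acid catalysis that could move the acetonide.

Step 7
Reactants: 7 6,7-dideoxy-3,4-O-isopropylidene-L-galacto-hept-6-ynono-1,5-lactone
Product: 8 6,7-dideoxy-3,4-O-isopropylidene-2-O-triethylsilyl-L-galacto-hept-6-ynono-1,5-lactone
Conditions: Et3SiCl, imidazole, CH2Cl2, 0 °C
Reagents that add atoms: chlorotriethylsilane, CC[Si](Cl)(CC)CC
Why: Imidazole-mediated silylation protects the α-hydroxy lactone without strong base; the triethylsilyl ether survives amide bases and heat and is later removed by the acid that cleaves the acetonide.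

Step 8
Reactants: 8 6,7-dideoxy-3,4-O-isopropylidene-2-O-triethylsilyl-L-galacto-hept-6-ynono-1,5-lactone
Product: 10 (E)-7-chloro-6,7-dideoxy-3,4-O-isopropylidene-2-O-triethylsilyl-L-galacto-hept-6-enono-1,5-lactone, via alkenylzirconocene chloride 9 (not isolated)
Conditions: Cp2Zr(H)Cl (1.3 equiv), CH2Cl2, rt, 20 min; N-chlorosuccinimide, 0 °C
Reagents that add atoms: N-chlorosuccinimide, O=C1CCC(=O)N1Cl
Why: Hydrozirconation adds Zr–H syn to the terminal alkyne with zirconium at the terminus, and chlorination of the carbon–zirconium bond with retention should give only the (E)-chloroalkene; the alkyne reacts much faster than the lactone carbonyl.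

Step 9
Reactants: 10 (E)-7-chloro-6,7-dideoxy-3,4-O-isopropylidene-2-O-triethylsilyl-L-galacto-hept-6-enono-1,5-lactone
Product: 13 (3aR,4S,5R,7aR)-5-chloro-2,2-dimethyl-4-(triethylsilyloxy)-3a,4,5,7a-tetrahydro-1,3-benzodioxole-4-carboxylic acid, via cyclic silyl ketene acetal 11 (not isolated), via trimethylsilyl ester 12 (not isolated)
Conditions: Me3SiCl–Et3N (premixed), LiN(SiMe3)2, THF, −78 °C to rt; toluene, 100 °C; aq. citric acid–THF, rt
Reagents that add atoms: none
Why: LiN(SiMe3)2 removes H5 of the lactone in the presence of Me3SiCl, so the enolate is trapped at once as the cyclic silyl ketene acetal 11, which on heating undergoes a concerted [3,3] sigmatropic shift: the ketene acetal carbon bonds to the chlorine-bearing alkene terminus, the allylic C–O bond of the lactone breaks and the alkene moves into the new ring. This is the Ireland–Claisen rearrangement in its lactone ring-contraction form, known for ω-alkenyl lactones that give cycloalkene carboxylic acids. The six-membered carbocycle closes by carbon–carbon bond formation across the lactone, through a bicyclo[2.2.2]octane-like array in which the two-carbon bridge C3–C4 of the sugar forces the six-atom pericyclic array into a boat, the new bond being made between the two bridgehead positions. The quaternary centre C1 (target numbering) is controlled by C2 of the sugar, because the alkenyl arm can reach the ketene acetal only on the lactone face that it occupies, the face of the acetonide oxygens, so the silyloxy group ends cis to O2 and O3 and the carboxyl on the other face; C6 is controlled by the (E)-alkene geometry within the boat, which turns chlorine outward and therefore trans to the C1 oxygen. The selectivity needed is survival of the enolate against β-elimination of the C4 oxygen, which is secured by silylation as the enolate forms at −78 °C, so that only the neutral ketene acetal is warmed, and by that oxygen being a tethered ketal oxygen and a poor leaving group.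

Step 10
Reactants: 13 the rearranged acid (5-chloro-4-triethylsilyloxy acetonide carboxylic acid)
Product: 14 methyl (3aR,4S,5R,7aR)-5-chloro-2,2-dimethyl-4-(triethylsilyloxy)-3a,4,5,7a-tetrahydro-1,3-benzodioxole-4-carboxylate
Conditions: Me3SiCHN2, toluene–MeOH (4:1), 0 °C
Reagents that add atoms: trimethylsilyldiazomethane, C[Si](C)(C)C=[N+]=[N-]
Why: O-Methylation by diazomethane released in situ esterifies the hindered acid under neutral conditions that the allylic chloride, silyl ether and acetonide tolerate.

Step 11
Reactants: 14 the methyl ester of 13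
Product: 16 methyl (1R,2R,3R,6S)-2,3-dihydroxy-7-oxabicyclo[4.1.0]hept-4-ene-1-carboxylate, via chloro triol methyl ester 15 (not isolated)
Conditions: CF3CO2H–H2O (9:1), 0 °C to rt; evaporation with toluene; K2CO3, MeOH, 0 °C
Reagents that add atoms: none
Why: Acid hydrolysis removes the triethylsilyl ether and the acetonide together, and carbonate then closes the oxirane by intramolecular SN2 displacement (chlorohydrin to epoxide) of the allylic chloride by the anti C1 alkoxide, with inversion at C6, so the oxirane forms cis to O2 and O3.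

Step 12
Reactants: 16 the epoxy diol methyl ester
Product: 17 methyl (1R,2R,3R,6S)-2-hydroxy-3-(triethylsilyloxy)-7-oxabicyclo[4.1.0]hept-4-ene-1-carboxylate
Conditions: Et3SiCl (1.05 equiv), imidazole, CH2Cl2, −40 °C
Reagents that add atoms: chlorotriethylsilane, CC[Si](Cl)(CC)CC
Why: Kinetic monosilylation should choose the allylic C3 hydroxyl, because the C2 hydroxyl is flanked by the fully substituted C1 and deactivated by the neighbouring ester.

Step 13
Reactants: 17 the C3 triethylsilyl ether of 16
Product: 18 (1R,2R,3R,6S)-1-(hydroxymethyl)-3-(triethylsilyloxy)-7-oxabicyclo[4.1.0]hept-4-en-2-ol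
Conditions: LiBH4, THF, 0 °C
Reagents that add atoms: none
Why: Hydride reduction of the α-oxygenated (glycidic) ester, assisted by the neighbouring C2 hydroxyl, gives the primary alcohol C7 and should spare the vinyl oxirane and the silyl ether.

Step 14
Reactants: 18 the C7,C2-diol with O3 silylated; 19 benzoyl chloride
Product: 20 [(1S,2R,3R,6S)-2-(benzoyloxy)-3-(triethylsilyloxy)-7-oxabicyclo[4.1.0]hept-4-en-1-yl]methyl benzoate
Conditions: BzCl (2.5 equiv), pyridine, DMAP (cat.), CH2Cl2, 0 °C to rt
Reagents that add atoms: benzoyl chloride (second equivalent of 19, for the second benzoate), O=C(Cl)c1ccccc1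
Why: DMAP-catalysed acylation consumes two equivalents of benzoyl chloride and installs both benzoates in one operation on the only two free hydroxyls, first the primary O7 and then the secondary O2.

Step 15
Reactants: 20 the O3-silylated dibenzoate
Product: 21 [(1S,2R,3R,6S)-2-(benzoyloxy)-3-hydroxy-7-oxabicyclo[4.1.0]hept-4-en-1-yl]methyl benzoate
Conditions: Et3N·3HF, THF, rt
Reagents that add atoms: none
Why: Fluoride-mediated desilylation under weakly acidic, non-basic conditions should free O3 without benzoyl migration from the cis O2 and without opening the vinyl oxirane.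

Compound list
1 | D-galactose | O=C[C@H](O)[C@@H](O)[C@@H](O)[C@H](O)CO | starting material
2 | benzyl α-D-galactopyranoside | OC[C@H]1O[C@H](OCc2ccccc2)[C@H](O)[C@@H](O)[C@H]1O | intermediate
3 | benzyl 3,4-O-isopropylidene-α-D-galactopyranoside | OC[C@H]1O[C@H](OCc2ccccc2)[C@H](O)[C@H]2OC(C)(C)O[C@@H]12 | intermediate
4 | benzyl 3,4-O-isopropylidene-α-D-galactopyranosiduronic acid | OC(=O)[C@H]1O[C@H](OCc2ccccc2)[C@H](O)[C@H]2OC(C)(C)O[C@@H]12 | intermediate
5 | 3,4-O-isopropylidene-D-galactopyranuronic acid (lactol, both anomers) | OC(=O)[C@H]1OC(O)[C@H](O)[C@H]2OC(C)(C)O[C@@H]12 | intermediate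
6 | 6,7-dideoxy-3,4-O-isopropylidene-L-galacto-hept-6-ynonic acid (hydroxyls at sugar O2 and O5) | C#C[C@H](O)[C@H]1OC(C)(C)O[C@H]1[C@H](O)C(=O)O | intermediate
7 | 6,7-dideoxy-3,4-O-isopropylidene-L-galacto-hept-6-ynono-1,5-lactone (6,2-lactone in sugar numbering) | C#C[C@H]1[C@H]2OC(C)(C)O[C@H]2[C@H](O)C(=O)O1 | intermediate
8 | 6,7-dideoxy-3,4-O-isopropylidene-2-O-triethylsilyl-L-galacto-hept-6-ynono-1,5-lactone | C#C[C@H]1[C@H]2OC(C)(C)O[C@H]2[C@H](O[Si](CC)(CC)CC)C(=O)O1 | intermediate
9 | (E)-alkenylzirconocene chloride from 8 (zirconium on the terminal carbon) | Cl[Zr](/C=C/[C@H]1[C@H]2OC(C)(C)O[C@H]2[C@H](O[Si](CC)(CC)CC)C(=O)O1)(C1C=CC=C1)C1C=CC=C1 | intermediate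
10 | (E)-7-chloro-6,7-dideoxy-3,4-O-isopropylidene-2-O-triethylsilyl-L-galacto-hept-6-enono-1,5-lactone (6,2-lactone of 5-O-triethylsilyl-3,4-O-isopropylidene-D-galacturonic acid with C1 as (E)-2-chlorovinyl) | Cl/C=C/[C@H]1[C@H]2OC(C)(C)O[C@H]2[C@H](O[Si](CC)(CC)CC)C(=O)O1 | intermediate
11 | cyclic trimethylsilyl ketene acetal of 10 | Cl/C=C/[C@H]1[C@H]2OC(C)(C)O[C@H]2C(O[Si](CC)(CC)CC)=C(O[Si](C)(C)C)O1 | intermediate
12 | trimethylsilyl ester of 13 | C[Si](C)(C)OC(=O)[C@]1(O[Si](CC)(CC)CC)[C@H](Cl)C=C[C@H]2OC(C)(C)O[C@@H]12 | intermediate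
13 | (3aR,4S,5R,7aR)-5-chloro-2,2-dimethyl-4-(triethylsilyloxy)-3a,4,5,7a-tetrahydro-1,3-benzodioxole-4-carboxylic acid (O1, O2, O3 on one face; CO2H and Cl on the other) | OC(=O)[C@]1(O[Si](CC)(CC)CC)[C@H](Cl)C=C[C@H]2OC(C)(C)O[C@@H]12 | intermediate
14 | methyl ester of 13 | COC(=O)[C@]1(O[Si](CC)(CC)CC)[C@H](Cl)C=C[C@H]2OC(C)(C)O[C@@H]12 | intermediate
15 | methyl (1S,2R,3R,6R)-6-chloro-1,2,3-trihydroxycyclohex-4-ene-1-carboxylate | COC(=O)[C@]1(O)[C@H](Cl)C=C[C@@H](O)[C@H]1O | intermediate
16 | methyl (1R,2R,3R,6S)-2,3-dihydroxy-7-oxabicyclo[4.1.0]hept-4-ene-1-carboxylate | COC(=O)[C@]12O[C@H]1C=C[C@@H](O)[C@H]2O | intermediate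
17 | methyl (1R,2R,3R,6S)-2-hydroxy-3-(triethylsilyloxy)-7-oxabicyclo[4.1.0]hept-4-ene-1-carboxylate | COC(=O)[C@]12O[C@H]1C=C[C@@H](O[Si](CC)(CC)CC)[C@H]2O | intermediate
18 | (1R,2R,3R,6S)-1-(hydroxymethyl)-3-(triethylsilyloxy)-7-oxabicyclo[4.1.0]hept-4-en-2-ol | OC[C@]12O[C@H]1C=C[C@@H](O[Si](CC)(CC)CC)[C@H]2O | intermediate
19 | benzoyl chloride | O=C(Cl)c1ccccc1 | starting material
20 | [(1S,2R,3R,6S)-2-(benzoyloxy)-3-(triethylsilyloxy)-7-oxabicyclo[4.1.0]hept-4-en-1-yl]methyl benzoate | O=C(OC[C@]12O[C@H]1C=C[C@@H](O[Si](CC)(CC)CC)[C@H]2OC(=O)c1ccccc1)c1ccccc1 | intermediate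
21 | [(1S,2R,3R,6S)-2-(benzoyloxy)-3-hydroxy-7-oxabicyclo[4.1.0]hept-4-en-1-yl]methyl benzoate | O=C(OC[C@]12O[C@H]1C=C[C@@H](O)[C@H]2OC(=O)c1ccccc1)c1ccccc1 | target

Total step count: 15. Longest linear sequence: 15 steps (D-galactose 1 to 21; benzoyl chloride 19 enters in step 14).

Steps most likely to fail

Step 9. The lactone enolate may lose the C4 oxygen by β-elimination before it is silylated, or the ketene acetal may decompose before the strained boat is reached. The fallback sets out from 10 and returns at 13. It runs the same [3,3] shift at the aldehyde oxidation level, with no enolate at any point. Reduction of 10 with i-Bu2AlH (CH2Cl2, −78 °C) should give the lactol F1. Mesylation with in situ elimination (MsCl, excess Et3N, CH2Cl2, 0 °C to reflux) should give the cyclic 2-silyloxy enol ether F2, a 2-alkenyl-3,4-dihydro-2H-pyran. Thermal Claisen rearrangement, known for this class of allyl vinyl ethers (o-dichlorobenzene with a trace of Et3N, sealed tube, about 200 °C), goes through the same tether-enforced boat and should give the aldehyde F3 with the same C1 and C6 configurations. Pinnick oxidation (NaClO2, NaH2PO4, 2-methyl-2-butene, t-BuOH–H2O) then gives 13.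

Step 5. The lactol may open slowly, and the free α-hydroxy aldehyde may epimerise at C2 through its enediolate under the basic conditions. The fallback sets out from 5 and returns at 10, bypassing steps 5 to 8 by a non-basic chromium-mediated olefination that makes the chloroalkene directly. Esterification of 5 (Me3SiCHN2, toluene–MeOH) should give the lactol methyl ester F4. Takai olefination (CrCl2, CHCl3, THF, 65 °C) of the small equilibrium share of open hydroxy aldehyde should give the (E)-chloroalkene diol ester F5. Saponification (LiOH, THF–H2O, 0 °C) gives the dihydroxy acid F6, and EDC lactonisation as in step 6 gives the chlorovinyl hydroxy lactone F7. Silylation as in step 7 then gives 10.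

Step 12. The two cis-hydroxyls may be poorly discriminated, or the silyl group may migrate between them. The fallback sets out from 16 and returns at 21, replacing site-selective silylation by a stereoelectronically controlled orthoester opening. Reduction of 16 (LiBH4, THF, 0 °C) gives the epoxy triol F8. Trimethyl orthobenzoate with a trace of camphorsulfonic acid (CH2Cl2, rt) should tie the cis-2,3-diol into the cyclic orthobenzoate F9 and leave the C7 hydroxyl free. Benzoylation (BzCl, pyridine) gives the orthoester benzoate F10. Brief treatment with 80% aqueous AcOH opens the orthoester to the hydroxy benzoate with the acyl group on the pseudo-axial oxygen; this is expected to be O2, since A(1,2) strain against the C1 substituent keeps O2 pseudo-axial, and the product is then 21.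

Further compounds
F1 | step 9 | lactol from reduction of 10 (2-silyloxy, 3,4-acetonide, (E)-chlorovinyl) | Cl/C=C/[C@H]1[C@H]2OC(C)(C)O[C@H]2[C@H](O[Si](CC)(CC)CC)C(O)O1
F2 | step 9 | cyclic enol ether (2-alkenyl-5-silyloxy-3,4-dihydro-2H-pyran with 3,4-acetonide) | Cl/C=C/[C@H]1[C@H]2OC(C)(C)O[C@H]2C(O[Si](CC)(CC)CC)=CO1
F3 | step 9 | (3aR,4S,5R,7aR)-5-chloro-2,2-dimethyl-4-(triethylsilyloxy)-3a,4,5,7a-tetrahydro-1,3-benzodioxole-4-carbaldehyde | O=C[C@]1(O[Si](CC)(CC)CC)[C@H](Cl)C=C[C@H]2OC(C)(C)O[C@@H]12
F4 | step 5 | methyl 3,4-O-isopropylidene-D-galactopyranuronate (lactol) | COC(=O)[C@H]1OC(O)[C@H](O)[C@H]2OC(C)(C)O[C@@H]12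
F5 | step 5 | methyl (E)-7-chloro-6,7-dideoxy-3,4-O-isopropylidene-L-galacto-hept-6-enonate | Cl/C=C/[C@H](O)[C@H]1OC(C)(C)O[C@H]1[C@H](O)C(=O)OC
F6 | step 5 | (E)-7-chloro-6,7-dideoxy-3,4-O-isopropylidene-L-galacto-hept-6-enonic acid | Cl/C=C/[C@H](O)[C@H]1OC(C)(C)O[C@H]1[C@H](O)C(=O)O
F7 | step 5 | (E)-7-chloro-6,7-dideoxy-3,4-O-isopropylidene-L-galacto-hept-6-enono-1,5-lactone | Cl/C=C/[C@H]1[C@H]2OC(C)(C)O[C@H]2[C@H](O)C(=O)O1
F8 | step 12 | (1R,2R,3R,6S)-1-(hydroxymethyl)-7-oxabicyclo[4.1.0]hept-4-ene-2,3-diol | OC[C@]12O[C@H]1C=C[C@@H](O)[C@H]2O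
F9 | step 12 | cyclic 2,3-O-(methoxy)(phenyl)methylidene orthoester of F8 with free C7 hydroxyl (orthoester carbon as a mixture) | OC[C@]12O[C@H]1C=C[C@H]3OC(OC)(c4ccccc4)O[C@@H]23
F10 | step 12 | C7 benzoate of F9 | O=C(OC[C@]12O[C@H]1C=C[C@H]3OC(OC)(c4ccccc4)O[C@@H]23)c1ccccc1
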